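**Direct plan and its weak steps**

A direct plan would buy ring A as (4R,6R)-actinol A1, convert it by silylation, enol triflation and Stille vinylation into the vinylcyclohexene A2, and close ring B by a thermal Diels–Alder reaction with the ynal A3 (bonds C9–C10 and C7–C8) to give the dienal A4.
Epoxidation and methylenation to the epoxy diene A5, a reductive epoxide rearrangement to the cis-fused silyl ether A6, hydroboration/B-alkyl Suzuki coupling with 4-bromofuran-2(5H)-one A7 and desilylation would finish.
First weakness, the Diels–Alder ring closure: the diene terminus that must become the quaternary C10 is tetrasubstituted and flanked by the C4 gem-dimethyl group, so the diene is twisted out of the s-cis form, and its face is steered only by the remote C2 silyl ether.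
Second weakness, the epoxide-to-cis-decalin rearrangement: C5 and C6 are not set when the ring forms but corrected afterwards (net anti addition of H and O across C5=C6) by a hydride-shift/reduction relay without precedent on a fully substituted ring-fusion epoxide.
Third weakness, the silyl/redox run: three silyl ethers are put on and removed, and C11 passes through CHO, vinyl and borane stages that add no skeletal bond.

**Retrosynthetic overview of the new route**

- Ring B is taken from a benzene ring: phenol 1 → chloroquinone ester 4, whose quinone carbonyls are C6 and C9, whose ester carbon is C17 and whose ring methyl is C20; chlorine on C7 blocks the ester-bearing C7=C8 bond.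
- Key disconnection C1–C10/C4–C5: ring A is closed last, onto C5=C10 of ring B, by a catalytic enantioselective Diels–Alder reaction with the mesityl oxide-derived 2-silyloxydiene 7 (C1–C4, carrying the C4 gem-dimethyl group and the C2 oxygen). The unhindered CH2 terminus makes the quaternary C10, and the cis C5/C10 fusion is set in the ring-forming step itself.
- C6 is then set by hydride on the flat ene-dione; Zn removes Cl and C7=C8; the C9/C8 β-keto ester becomes the enol triflate that fixes C8=C9 and takes C11–C16 as a furylethylzinc reagent (furan = latent butenolide); one i-Bu2AlH step gives C17–OH and 2α-OH.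
- No hydroxyl protecting group is used, the ring fusion is never corrected after ring closure, and the diene terminus that forms the quaternary centre is the unhindered one.

Key step: step 4

Convention: labdane numbering (C1–C20) and α/β (β = face of the C10 methyl group) are used for all bicyclic compounds.
Assumption: the sense of enantioselection in step 4 is taken from the accepted pre-transition-state model for oxazaborolidinium–quinone complexes; the (R)-catalyst is written, and its mirror image would be used if that model assigns the opposite face.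

**Route**

Step 1
Reactants: 1 methyl 3-hydroxy-5-methylbenzoate
Product: 2 methyl 5-methyl-3,6-dioxocyclohexa-1,4-diene-1-carboxylate
Conditions: K2[ON(SO3)2] (2.5 equiv), KH2PO4 buffer, acetone/H2O, 0 °C → rt
Reagents that add atoms: dipotassium nitrosodisulfonate, [K+].[K+].[O]N(S(=O)(=O)[O-])S(=O)(=O)[O-]
Why: Teuber oxidation: the nitroxyl radical abstracts the phenolic hydrogen and a second equivalent adds at the only free para position (C9), as in the conversion of 3,5-disubstituted phenols into 2,6-disubstituted 1,4-benzoquinones; no stereocentre is involved.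

Step 2
Reactants: 2 methyl 5-methyl-3,6-dioxocyclohexa-1,4-diene-1-carboxylate
Product: 4 methyl 2-chloro-5-methyl-3,6-dioxocyclohexa-1,4-diene-1-carboxylate, via chlorohydroquinone ester 3 (not isolated)
Conditions: HCl (4 M in 1,4-dioxane, 1.5 equiv), CH2Cl2, 0 °C; then Ag2O (2 equiv), MgSO4, rt
Reagents that add atoms: hydrogen chloride, Cl
Why: Quinone hydrochlorination should put chloride on C7, the ring carbon β to both C9=O and the ester and thus the most electrophilic position of a 2-acylquinone, and Ag2O reoxidises the hydroquinone; the chlorine makes C7=C8 tetrasubstituted and removes the C7–H that would let a Michael adduct aromatise.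

Step 3
Reactants: 5 mesityl oxide (4-methylpent-3-en-2-one)
Product: 7 triisopropyl[(4-methylpenta-1,3-dien-2-yl)oxy]silane, via lithium dienolate 6 (not isolated)
Conditions: LiN(i-Pr)2 (1.1 equiv), THF, −78 °C; i-Pr3SiOSO2CF3 (1.15 equiv), −78 → 0 °C
Reagents that add atoms: triisopropylsilyl trifluoromethanesulfonate, CC(C)[Si](OS(=O)(=O)C(F)(F)F)(C(C)C)C(C)C
Why: Kinetic deprotonation of the enone at the α′-methyl group gives the cross-conjugated dienolate, whose O-silylation gives the 2-silyloxydiene; no stereocentre is involved.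

Step 4
Reactants: 4 methyl 2-chloro-5-methyl-3,6-dioxocyclohexa-1,4-diene-1-carboxylate; 7 triisopropyl[(4-methylpenta-1,3-dien-2-yl)oxy]silane
Product: 8 methyl 3-chloro-5,5,8a-trimethyl-1,4-dioxo-7-[(triisopropylsilyl)oxy]-1,4,4a,5,8,8a-hexahydronaphthalene-2-carboxylate (cis-fused; 5β-H; 10β-CH3)
Conditions: (R)-1-(2-methylphenyl)-3,3-diphenyltetrahydro-1H,3H-pyrrolo[1,2-c][1,3,2]oxazaborole (20 mol %), AlBr3 (16 mol %), 7 (1.5 equiv), CH2Cl2, −78 → −40 °C
Reagents that add atoms: none
Why: This is a Lewis-acid-catalysed, strongly asynchronous Diels–Alder reaction in which the oxazaborolidinium ion should bind the C6 carbonyl through its only unhindered lone pair (syn to C5–H; both lone pairs of C9=O are flanked by CH3 and CO2CH3), so that C10 becomes the β-carbon, the nucleophilic CH2 terminus (C1) of the diene bonds to C10 first and the CMe2 terminus (C4) then closes onto C5. The closest known reaction types are the enantioselective oxazaborolidinium-catalysed Diels–Alder reactions of substituted 1,4-benzoquinones with 2-silyloxy-1,3-dienes and the Lewis-acid Diels–Alder reactions of 4,4-disubstituted 2-silyloxydienes with hindered enones. Ring A is closed in the intermolecular [4+2] mode onto the C5=C10 bond of the pre-formed ring B. C5 and C10 are set together: their relative configuration (C20 and 5-H cis, the cis-decalin) follows from suprafacial addition to the ring alkene, their absolute configuration from the catalyst, which shields one face of the bound quinone. The step needs site selectivity (C5=C10 over C7=C8, secured by the Cl/CO2CH3 tetrasubstitution of C7=C8) and regioselectivity (secured by the catalyst position and by the fact that the other orientation would join the two fully substituted carbons C4 and C10).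

Step 5
Reactants: 8 methyl 3-chloro-5,5,8a-trimethyl-1,4-dioxo-7-[(triisopropylsilyl)oxy]-1,4,4a,5,8,8a-hexahydronaphthalene-2-carboxylate
Product: 9 methyl 3-chloro-4-hydroxy-5,5,8a-trimethyl-1-oxo-7-[(triisopropylsilyl)oxy]-1,4,4a,5,8,8a-hexahydronaphthalene-2-carboxylate (6α-OH; 5β-H; 10β-CH3)
Conditions: LiAlH(O-t-Bu)3 (1.2 equiv), THF, −78 °C
Reagents that add atoms: none
Why: Chemoselective 1,2-reduction of the less hindered C6 ketone (C9=O lies between the quaternary C10 and the substituted C8) on the still flat ene-dione ring: hydride should enter anti to the pseudo-axial C5–C4 bond from the convex β face, as in hydride reductions of cis-fused quinone–diene adducts, which sets 6α-OH.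

Step 6
Reactants: 9 methyl 3-chloro-4-hydroxy-5,5,8a-trimethyl-1-oxo-7-[(triisopropylsilyl)oxy]-1,4,4a,5,8,8a-hexahydronaphthalene-2-carboxylate
Product: 11 methyl 1,4-dihydroxy-5,5,8a-trimethyl-7-oxo-3,4,4a,5,6,7,8,8a-octahydronaphthalene-2-carboxylate (enol form of the C9/C8 β-keto ester; 6α-OH; 5β-H; 10β-CH3), via silyl enol ether 10 (not isolated)
Conditions: Zn dust (10 equiv), AcOH/THF 1:3, 0 °C → rt; filtration; then Bu4NF/AcOH (1:1, 1.5 equiv), THF, 0 °C
Reagents that add atoms: none
Why: Dissolving-metal reduction of the β-chloro alkylidene β-keto ester: two-electron reduction, E1cB loss of chloride and a second two-electron reduction should give the C7 methylene and the C9/C8 β-keto ester without touching C5, C6 or C10, and buffered fluoride then cleaves the silyl enol ether to the C2 ketone.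

Step 7
Reactants: 11 methyl 1,4-dihydroxy-5,5,8a-trimethyl-7-oxo-3,4,4a,5,6,7,8,8a-octahydronaphthalene-2-carboxylate
Product: 13 methyl 4-hydroxy-5,5,8a-trimethyl-7-oxo-1-[(trifluoromethanesulfonyl)oxy]-3,4,4a,5,6,7,8,8a-octahydronaphthalene-2-carboxylate, via sodium enolate 12 (not isolated)
Conditions: NaH (1.05 equiv), THF, 0 °C; PhNTf2 (1.1 equiv), 0 °C → rt
Reagents that add atoms: N-phenylbis(trifluoromethanesulfonimide), O=S(=O)(N(c1ccccc1)S(=O)(=O)C(F)(F)F)C(F)(F)F
Why: Enol triflate formation: with one equivalent of base only the β-keto ester is deprotonated and its enolate is O-sulfonylated, and because C10 is quaternary the enol double bond can only be C8=C9.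

Step 8
Reactants: 14 2-(furan-3-yl)ethan-1-ol
Product: 15 3-(2-iodoethyl)furan
Conditions: I2, PPh3, imidazole, CH2Cl2, 0 °C → rt
Reagents that add atoms: iodine, II
Why: Appel-type iodination of a primary alcohol; no stereocentre is involved.

Step 9
Reactants: 13 methyl 4-hydroxy-5,5,8a-trimethyl-7-oxo-1-[(trifluoromethanesulfonyl)oxy]-3,4,4a,5,6,7,8,8a-octahydronaphthalene-2-carboxylate; 15 3-(2-iodoethyl)furan
Product: 17 methyl 1-[2-(furan-3-yl)ethyl]-4-hydroxy-5,5,8a-trimethyl-7-oxo-3,4,4a,5,6,7,8,8a-octahydronaphthalene-2-carboxylate, via organozinc iodide 16 (not isolated)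
Conditions: 15 (3 equiv), Zn dust (4.5 equiv, activated with BrCH2CH2Br/Me3SiCl), DMA, 40 °C; then 13, PdCl2(dppf) (5 mol %), THF/DMA, rt → 40 °C
Reagents that add atoms: none
Why: Negishi coupling: the primary alkylzinc iodide tolerates the ketone and, in excess, the free hydroxyl, and the β-triflyloxy enoate is activated for oxidative addition; the base-free conditions leave the stereocentres and the position of C8=C9 unchanged.

Step 10
Reactants: 17 methyl 1-[2-(furan-3-yl)ethyl]-4-hydroxy-5,5,8a-trimethyl-7-oxo-3,4,4a,5,6,7,8,8a-octahydronaphthalene-2-carboxylate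
Product: 18 15,16-epoxy-5β-labda-8,13(16),14-triene-2α,6α,17-triol
Conditions: i-Bu2AlH (6 equiv), CH2Cl2, −78 → 0 °C; aq. potassium sodium tartrate
Reagents that add atoms: none
Why: i-Bu2AlH reduction of the enoate to the allylic alcohol (C17) and of the C2 ketone: in the cis-decalin conformer that keeps C20 equatorial on ring A and the 6α-aluminoxy group equatorial on ring B, C9 and the 4α-methyl group are syn-axial on the α face of ring A, so hydride should attack C2 from the β face and give 2α-OH (trans to C20).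

Step 11
Reactants: 18 15,16-epoxy-5β-labda-8,13(16),14-triene-2α,6α,17-triol
Product: 20 2α,6α,17-trihydroxy-5β-labda-8,13-dien-15,16-olide (CNP0293367.1), via hydroxybutenolide 19 (not isolated)
Conditions: O2, visible light, 5,10,15,20-tetraphenylporphyrin (1 mol %), i-Pr2NEt (5 equiv), CH2Cl2, −78 °C; then NaBH4 (4 equiv), EtOH, 0 °C; then 1 M HCl to pH 3
Reagents that add atoms: oxygen (as singlet oxygen), O=O
Why: Singlet-oxygen [4+2] addition to the furan and base-directed Kornblum–DeLaMare opening at the unhindered C15–H give the 16-hydroxy-15,16-olide, whose masked aldehyde is reduced by NaBH4 so that relactonisation gives the β-substituted butenolide; at −78 °C the furan should react much faster than the hindered tetrasubstituted C8=C9 bond, and no stereocentre is touched.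

**Compound list**

1 | methyl 3-hydroxy-5-methylbenzoate | COC(=O)c1cc(C)cc(O)c1 | starting material
2 | methyl 5-methyl-3,6-dioxocyclohexa-1,4-diene-1-carboxylate | COC(=O)C1=CC(=O)C=C(C)C1=O | intermediate
3 | methyl 2-chloro-3,6-dihydroxy-5-methylbenzoate | COC(=O)c1c(Cl)c(O)cc(C)c1O | intermediate
4 | methyl 2-chloro-5-methyl-3,6-dioxocyclohexa-1,4-diene-1-carboxylate | COC(=O)C1=C(Cl)C(=O)C=C(C)C1=O | intermediate
5 | mesityl oxide (4-methylpent-3-en-2-one) | CC(=O)C=C(C)C | starting material
6 | lithium 4-methylpenta-1,3-dien-2-olate | [Li+].[O-]C(=C)C=C(C)C | intermediate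
7 | triisopropyl[(4-methylpenta-1,3-dien-2-yl)oxy]silane | C=C(O[Si](C(C)C)(C(C)C)C(C)C)C=C(C)C | intermediate
8 | methyl 3-chloro-5,5,8a-trimethyl-1,4-dioxo-7-[(triisopropylsilyl)oxy]-1,4,4a,5,8,8a-hexahydronaphthalene-2-carboxylate (cis-fused, 5β-H, 10β-CH3) | CC1(C)C=C(O[Si](C(C)C)(C(C)C)C(C)C)C[C@]2(C)C(=O)C(C(=O)OC)=C(Cl)C(=O)[C@H]12 | intermediate
9 | methyl 3-chloro-4-hydroxy-5,5,8a-trimethyl-1-oxo-7-[(triisopropylsilyl)oxy]-1,4,4a,5,8,8a-hexahydronaphthalene-2-carboxylate (6α-OH, 5β-H, 10β-CH3) | CC1(C)C=C(O[Si](C(C)C)(C(C)C)C(C)C)C[C@]2(C)C(=O)C(C(=O)OC)=C(Cl)[C@H](O)[C@H]12 | intermediate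
10 | methyl 1,4-dihydroxy-5,5,8a-trimethyl-7-[(triisopropylsilyl)oxy]-3,4,4a,5,8,8a-hexahydronaphthalene-2-carboxylate (enol form, 6α-OH, 5β-H, 10β-CH3) | CC1(C)C=C(O[Si](C(C)C)(C(C)C)C(C)C)C[C@]2(C)C(O)=C(C(=O)OC)C[C@H](O)[C@H]12 | intermediate
11 | methyl 1,4-dihydroxy-5,5,8a-trimethyl-7-oxo-3,4,4a,5,6,7,8,8a-octahydronaphthalene-2-carboxylate (enol form, 6α-OH, 5β-H, 10β-CH3) | CC1(C)CC(=O)C[C@]2(C)C(O)=C(C(=O)OC)C[C@H](O)[C@H]12 | intermediate
12 | sodium enolate of 11 | [Na+].CC1(C)CC(=O)C[C@]2(C)C([O-])=C(C(=O)OC)C[C@H](O)[C@H]12 | intermediate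
13 | methyl 4-hydroxy-5,5,8a-trimethyl-7-oxo-1-[(trifluoromethanesulfonyl)oxy]-3,4,4a,5,6,7,8,8a-octahydronaphthalene-2-carboxylate (6α-OH, 5β-H, 10β-CH3) | CC1(C)CC(=O)C[C@]2(C)C(OS(=O)(=O)C(F)(F)F)=C(C(=O)OC)C[C@H](O)[C@H]12 | intermediate
14 | 2-(furan-3-yl)ethan-1-ol | OCCc1ccoc1 | starting material
15 | 3-(2-iodoethyl)furan | ICCc1ccoc1 | intermediate
16 | [2-(furan-3-yl)ethyl]zinc iodide | I[Zn]CCc1ccoc1 | intermediate
17 | methyl 1-[2-(furan-3-yl)ethyl]-4-hydroxy-5,5,8a-trimethyl-7-oxo-3,4,4a,5,6,7,8,8a-octahydronaphthalene-2-carboxylate (6α-OH, 5β-H, 10β-CH3) | CC1(C)CC(=O)C[C@]2(C)C(CCc3ccoc3)=C(C(=O)OC)C[C@H](O)[C@H]12 | intermediate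
18 | 15,16-epoxy-5β-labda-8,13(16),14-triene-2α,6α,17-triol | CC1(C)C[C@H](O)C[C@]2(C)C(CCc3ccoc3)=C(CO)C[C@H](O)[C@H]12 | intermediate
19 | 2α,6α,16,17-tetrahydroxy-5β-labda-8,13-dien-15,16-olide | CC1(C)C[C@H](O)C[C@]2(C)C(CCC3=CC(=O)OC3O)=C(CO)C[C@H](O)[C@H]12 | intermediate
20 | 4-{2-[(4S,4aR,7S,8aS)-4,7-dihydroxy-2-(hydroxymethyl)-5,5,8a-trimethyl-3,4,4a,5,6,7,8,8a-octahydronaphthalen-1-yl]ethyl}furan-2(5H)-one | CC1(C)C[C@H](O)C[C@]2(C)C(CCC3=CC(=O)OC3)=C(CO)C[C@H](O)[C@H]12 | target

**Step count and risks**

Total step count: 11. Longest linear sequence: 9 (steps 1, 2, 4, 5, 6, 7, 9, 10, 11).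

Steps most likely to fail:

1. Step 4. The silyloxydiene may react in the Michael sense only (attack at C5 followed by aromatisation, or displacement of chloride at C7), the hindered CMe2 terminus may close slowly, or the catalyst may give poor enantioface control. The fallback sets out from 4 and 7: cycloaddition under the achiral mixed Lewis acid AlBr3/AlMe3 (CH2Cl2/toluene, −40 °C) would give 8 as the racemate, that is together with its mirror image ent-8 F1. Reduction as in step 5 would give 9 together with its mirror image ent-9 F2. A lipase-catalysed acetylation (Burkholderia cepacia lipase, vinyl acetate, MTBE, 30 °C), screened so that ent-9 is the fast-reacting enantiomer, would convert it into the acetate of ent-9 F3 and leave 9, at which the route is rejoined.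

2. Step 6. The zinc reduction may remove the C6 oxygen by reductive β-elimination, or the free β-keto ester may undergo acid-induced side reactions before it is trapped. The fallback sets out from 9: silylation (t-BuMe2SiOSO2CF3, 2,6-lutidine) would give the 6-O-(tert-butyldimethylsilyl) ether of 9 F4. Li[HB(s-Bu)3] (2.3 equiv, THF, −78 °C) followed by PhNTf2 would replace chloride by hydride through conjugate addition–elimination, reduce the resulting alkylidene β-keto ester in the 1,4-sense and trap the enolate directly as the doubly silylated C9 enol triflate F5, with no free β-keto ester and no acid. Negishi coupling with 16 as in step 9 would give the doubly silylated furylethyl enoate F6, and HCl in MeOH/THF would cleave both silyl groups to give 17, at which the route is rejoined.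

3. Step 11. Singlet oxygen may attack the tetrasubstituted C8=C9 bond in an ene reaction in competition with furan oxidation. The fallback sets out from 13 and brings the butenolide in ready-made: i-Bu2AlH as in step 10 would give the triol enol triflate F7; Stille coupling (CH2=CHSnBu3, Pd2(dba)3, AsPh3, LiCl, NMP) would give the 9-vinyl triol F8; hydroboration with 9-BBN would give the B-alkyl-9-borabicyclo[3.3.1]nonane F9; B-alkyl Suzuki–Miyaura coupling with 4-bromofuran-2(5H)-one F10 under PdCl2(dppf), AsPh3 and Cs2CO3 in DMF/H2O would give 20 directly.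

**Further compounds**

F1 | step 4 | ent-8 (mirror image of 8; part of the racemate) | CC1(C)C=C(O[Si](C(C)C)(C(C)C)C(C)C)C[C@@]2(C)C(=O)C(C(=O)OC)=C(Cl)C(=O)[C@@H]12
F2 | step 4 | ent-9 (mirror image of 9; part of the racemate) | CC1(C)C=C(O[Si](C(C)C)(C(C)C)C(C)C)C[C@@]2(C)C(=O)C(C(=O)OC)=C(Cl)[C@@H](O)[C@@H]12
F3 | step 4 | acetate of ent-9 | CC1(C)C=C(O[Si](C(C)C)(C(C)C)C(C)C)C[C@@]2(C)C(=O)C(C(=O)OC)=C(Cl)[C@@H](OC(C)=O)[C@@H]12
F4 | step 6 | 6-O-(tert-butyldimethylsilyl) ether of 9 | CC1(C)C=C(O[Si](C(C)C)(C(C)C)C(C)C)C[C@]2(C)C(=O)C(C(=O)OC)=C(Cl)[C@H](O[Si](C)(C)C(C)(C)C)[C@H]12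
F5 | step 6 | C9 enol triflate with 6-O-TBS ether and C2 triisopropylsilyl enol ether | CC1(C)C=C(O[Si](C(C)C)(C(C)C)C(C)C)C[C@]2(C)C(OS(=O)(=O)C(F)(F)F)=C(C(=O)OC)C[C@H](O[Si](C)(C)C(C)(C)C)[C@H]12
F6 | step 6 | 9-[2-(furan-3-yl)ethyl] enoate with 6-O-TBS ether and C2 triisopropylsilyl enol ether | CC1(C)C=C(O[Si](C(C)C)(C(C)C)C(C)C)C[C@]2(C)C(CCc3ccoc3)=C(C(=O)OC)C[C@H](O[Si](C)(C)C(C)(C)C)[C@H]12
F7 | step 11 | 2α,6α,17-triol C9 enol triflate | CC1(C)C[C@H](O)C[C@]2(C)C(OS(=O)(=O)C(F)(F)F)=C(CO)C[C@H](O)[C@H]12
F8 | step 11 | 9-vinyl 2α,6α,17-triol | CC1(C)C[C@H](O)C[C@]2(C)C(C=C)=C(CO)C[C@H](O)[C@H]12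
F9 | step 11 | C12 B-alkyl-9-borabicyclo[3.3.1]nonane of F8 | CC1(C)C[C@H](O)C[C@]2(C)C(CCB3C4CCCC3CCC4)=C(CO)C[C@H](O)[C@H]12
F10 | step 11 | 4-bromofuran-2(5H)-one | O=C1C=C(Br)CO1
A1 | direct plan | (4R,6R)-4-hydroxy-2,2,6-trimethylcyclohexan-1-one (actinol) | CC1(C)C[C@H](O)C[C@@H](C)C1=O
A2 | direct plan | tert-butyl{[(1R)-4-ethenyl-3,5,5-trimethylcyclohex-3-en-1-yl]oxy}dimethylsilane | CC1(C)C[C@H](O[Si](C)(C)C(C)(C)C)CC(C)=C1C=C
A3 | direct plan | 4-[(tert-butyldimethylsilyl)oxy]but-2-ynal | O=CC#CCO[Si](C)(C)C(C)(C)C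
A4 | direct plan | (7S,8aS)-7-(TBS-oxy)-2-(TBS-oxymethyl)-5,5,8a-trimethyl-3,5,6,7,8,8a-hexahydronaphthalene-1-carbaldehyde | CC1(C)C[C@H](O[Si](C)(C)C(C)(C)C)C[C@]2(C)C(C=O)=C(CO[Si](C)(C)C(C)(C)C)CC=C12
A5 | direct plan | 5α,6α-epoxy-2α,17-bis(TBS-oxy)-9-vinyl 8-ene | CC1(C)C[C@H](O[Si](C)(C)C(C)(C)C)C[C@]2(C)C(C=C)=C(CO[Si](C)(C)C(C)(C)C)C[C@@H]3O[C@]123
A6 | direct plan | 5β-H-6α-(triethylsilyloxy)-2α,17-bis(TBS-oxy)-9-vinyl 8-ene | CC1(C)C[C@H](O[Si](C)(C)C(C)(C)C)C[C@]2(C)C(C=C)=C(CO[Si](C)(C)C(C)(C)C)C[C@H](O[Si](CC)(CC)CC)[C@H]12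
A7 | direct plan | 4-bromofuran-2(5H)-one | O=C1C=C(Br)CO1
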